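A small charge of precatalyst, 20 µM against 20 mM of each substrate, is what to watch here, and the three flasks share it and part by temperature.

all flasks: left-handed substrate 20 mM; partner 40.0 mM; precatalyst 20 µM; right-handed substrate 20 mM; time 3.0 d
- alder: temperature 60 °C
- larch: temperature 40 °C
- ash: at 60 °C until 15 h, from then on at 40 °C

    partner + catalyst + left-handed substrate → catalyst + left-handed product (k1 = 23 L² mol⁻² s⁻¹, Ea1 = 47.0 kJ mol⁻¹)
    partner + catalyst + right-handed substrate → catalyst + right-handed product (k2 = 0.41 L² mol⁻² s⁻¹, Ea2 = 49.0 kJ mol⁻¹)
    left-handed substrate ⇌ right-handed substrate (k3 = 2.1 × 10⁻⁵ s⁻¹, Ea3 = 119 kJ mol⁻¹)
    partner → decomposed reagent (k4 = 7.8 × 10⁻⁶ s⁻¹, Ea4 = 117 kJ mol⁻¹)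
    precatalyst → catalyst (k5 = 6.1 × 10⁻⁶ s⁻¹, Ea5 = 103 kJ mol⁻¹)
    (constants at 60 °C)

- catalyst is single-handed; left-handed substrate and right-handed substrate are mirror images of each other, charged as a racemate, each of them at the stated concentration
- at 60 °C the constants are as listed, elsewhere as the activation energies make them
- an excess is the difference of the two amounts in percent of their sum
- an excess is below zero if the other one leads

1. the flask that comes out highest in excess of left-handed product over right-handed product, or "all alike" when all lie within 1.5 percentage points (alder / larch / ash / all alike)
2. excess of left-handed product over right-handed product at the end, alder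
3. excess of left-handed product over right-handed product at the end, larch
4. excess of left-handed product over right-handed product at the end, ash

The two coupling steps have partner and catalyst in common, so these cancel in their ratio, and product forms in the ratio s[left-handed substrate]/[right-handed substrate]. Here s is the constant of the left-handed step over that of the right-handed, 56.1 at 60 °C: the selectivity factor. While the substrate stays racemic, the excess being formed is therefore (s−1)/(s+1), which I call the ceiling, 96.5%.

Cooling to 40 °C slows the right-handed step more than the left-handed, by 3.1 against 3.0, so s becomes 58.7 and the ceiling 96.7%, a shift of 0.20 percentage points, less than the margin.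

But a gap between the substrates pulls the excess below the ceiling, so I take racemization as the fast step and reckon with the gap it leaves. In alder, at 1.32 d, when release alone has freed 0.5 of the catalyst and decomposition alone leaves 41.2% of the partner, I estimate that the left-handed substrate drains at 3.79 × 10⁻⁶ s⁻¹, slower than the 4.20 × 10⁻⁵ s⁻¹ of racemization both ways together. Their ratio is my estimate of the fractional gap, and it lowers the excess being formed at that moment to about 96.2%, which is my figure for alder.

Cooling, however, slows racemization by 16 and coupling by 3.0, so in larch, and in ash after 15 h, I can't take the substrate as racemic. I expect alder, larch and ash to stay below 96.7% and within 1.5 points of one another, since the ceilings lie closer than that, but for larch and ash this is a judgement and not a reckoning.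

The forecast gives all alike, with 96.2% for alder, 96.5% for larch and 96.1% for ash, holding that “slow catalyst release means the substrate is never far enough from racemic”.

The simulation gives all alike, with 96.3% for alder, 96.5% for larch and 96.3% for ash.

In ash at 3.00 d, coupling uses the left-handed substrate at 0.76 of the rate of its forward racemization, against 0.11 at 0.328 d, and with the left-handed substrate at 38.6% and the right-handed substrate at 46.8% of the two together charged, the selectivity factor puts the excess being formed at 95.9%. In the same ash flask left until 12 d, the left-handed substrate at 28.5% and the right-handed substrate at 36.5%, on the same scale, put it at 95.7%, and the excess of the product gathered there stands at 95.9%.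

The numbers of this flask were chosen freely; the flask was simulated.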